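The slowness of the midnight flask late on was what I had to explain. Its left-handed product gained 8.7 percentage points between 120 min and 180 min, but 1.1 points between 240 min and 300 min.

| flask | left-handed substrate | right-handed substrate | gas | free catalyst | temperature | remark | time |
|---|---|---|---|---|---|---|---|
| midnight | 0.036 M | 0.036 M | 3.8 mM (held) | 0.36 mM | 70 °C | the very flask that is asked about, followed so far |  |
| flask | 0.036 M | 0.036 M | 3.8 mM (held) | 0.36 mM | 70 °C |  | 8.0 h |

midnight run (percent of the left-handed substrate and right-handed substrate together charged)

| time / min | left-handed product / % | left-handed substrate / % |
|---|---|---|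
| 15.0 | 4.8 | 46.6 |
| 40.0 | 12.8 | 37.3 |
| 80.0 | 23.9 | 24.0 |
| 120 | 35.7 | 15.8 |
| 180 | 44.4 | 5.2 |
| 240 | 48.5 | 0.6 |
| 300 | 49.6 | 0.2 |

(scatter of a reading: 0.5 percentage points)

- free catalyst is single-handed; left-handed substrate and right-handed substrate are mirror images of each other, charged as a racemate, each of them at the stated concentration
- at the start none of coupling partner is dissolved
- left-handed product that was removed still counts
- steps under discussion: free catalyst + left-handed substrate <-> catalyst intermediate A; free catalyst + right-handed substrate <-> catalyst intermediate B; coupling partner + catalyst intermediate A -> free catalyst + left-handed product; coupling partner + catalyst intermediate B -> free catalyst + right-handed product; gas <-> coupling partner; coupling partner -> decomposition product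
- additions bring no volume worth counting
- the earlier runs do not show what temperature does; that part of a forecast is a guess

- grey: at 8.0 h raise the temperature by 10 K, then wait 2.5 h
- red: change nothing and wait 2.5 h more
- violet: at 8.0 h add free catalyst, 50.0% of the amount charged, then wait 2.5 h
- green: at 8.0 h take out 90% of the left-handed product then present, then wait 2.5 h

1. left-handed product, in percent of the left-handed substrate and right-handed substrate together first charged, at 8.0 h
2. the option that brings most further left-handed product ("none" if no option brings more than 2 percentage points) (grey / red / violet / green / none)
3. left-handed product present, with what was taken out counted in, in percent of the left-handed substrate and right-handed substrate together first charged, after grey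
4. left-handed product present, with what was taken out counted in, in percent of the left-handed substrate and right-handed substrate together first charged, after violet

Was the catalyst dying, or was the left-handed substrate going? The midnight readings show 55.1% of the left-handed substrate present at 120 min converted in the next hour, and 78.8% of that present at 180 min. So, as read, the share converted per hour did not fall as the left-handed substrate fell, and I saw no sign of lost catalyst.

By the listed steps, left-handed product comes from left-handed substrate, the limiting reagent here, so its ceiling was 50.0%. I therefore carried one quantity, the room: the ceiling minus the left-handed product present. The neighbouring flask read at 3.0 h has the same charge and looks nearly the same, yet the midnight reading gives it 5.6 points of room, above the 2 points margin. At 300 min the room read 0.4 points, within the scatter of 0.5 points. With the same charge, the two differ in room, so I committed to 50.0% at 8.0 h and to no useful option.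

The forecast gave 49.9%, none, 50% after grey and 50% after violet, holding that “No listed step interconverts the substrates or products”.

The flask gives 50.0%, best option none, 50.0% after grey and 50.0% after violet.

    free catalyst + left-handed substrate ⇌ catalyst intermediate A (K = 74.6 M⁻¹, k = 168 M⁻¹ s⁻¹, Ea = 41.0 kJ mol⁻¹, ΔH = 9.00 kJ mol⁻¹)
    free catalyst + right-handed substrate ⇌ catalyst intermediate B (K = 15.9 M⁻¹, k = 5.92 M⁻¹ s⁻¹, Ea = 58.0 kJ mol⁻¹, ΔH = −52.0 kJ mol⁻¹)
    coupling partner + catalyst intermediate A → free catalyst + left-handed product (k = 6.71 M⁻¹ s⁻¹, Ea = 48.0 kJ mol⁻¹)
    coupling partner + catalyst intermediate B → free catalyst + right-handed product (k = 3.20 M⁻¹ s⁻¹, Ea = 58.0 kJ mol⁻¹)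
    gas ⇌ coupling partner, rate k5*(csat - [coupling partner]) (kL = 0.00493 s⁻¹)
    coupling partner → decomposition product (k = 8.66 × 10⁻⁷ s⁻¹, Ea = 116 kJ mol⁻¹)
    (constants at 70 °C)

The room, read as 0.4 points at 300 min, stood at 0.0011 points in the flask at 8.0 h, but the flask was not at rest. At 8.0 h it still held 16.9% right-handed substrate and 15.8% of its catalyst as catalyst intermediate B. At 4800 min the right-handed substrate stands at 0%, right-handed product has gone from 33.0% to 50.0%, and left-handed product remains 50.0%. The further work lies on the other hand.

On the neighbour read at 2.0 h, the midnight reading gives a room of 14 points, so waiting still pays there. Computed, that flask holds 35.0% left-handed product and 14.8% left-handed substrate.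

The earlier runs and the new flask come from a simulation with made-up constants, and the scatter is random.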